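**Plan** (labdane numbering C1–C20 is used for atoms)

- Cuts, in retrosynthetic order: C7–O (allylic hydroxylation); C8–C9 (radical closure of ring B); C6–C7 (propargylation of a lactol); C9=C11 (Wittig, brings the whole side chain); then C1–C10 and C4–C5 together ([4+2]) and the C19–O–C6 ester.
- Enabling feature: ring A carries the contiguous centres C4, C5 and C10 with C19–O, C6 and the C10 methyl on one face. A temporary C19–O–C6(=O) ester can therefore tie a (Z)-diene (C1–C4, C18, C19) to an (E)-formylcrotonate (C5, C6, C9, C10, C20).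
- Forward: two achiral C6 and C5 pieces are esterified; one intramolecular Diels–Alder reaction closes ring A and a cis-fused γ-lactone. The lactone is then spent (C19 becomes the acetoxymethyl group, C6 the ring B methylene) and ring B is closed by a 6-exo vinyl-radical cyclisation.
- Stereochemistry: C4/C5/C10 relative configuration from the two alkene geometries; absolute configuration from a chiral oxazaborolidinium catalyst; C9 from a chair transition state on the rigid ring A; C7 from axial SeO2 hydroxylation; 13E from E-selective oxidation of prenol.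

Key step: step 7

Assumption: the (R)-diphenylprolinol-derived catalyst is taken to shield the enal face that would lead to the enantiomer of 9; should the sense prove opposite, the (S)-catalyst is used and nothing else changes.

**Route**

Step 1
Reactants: 1 4-methylfuran-2(5H)-one
Product: 2 4-methyl-2,5-dihydrofuran-2-ol
Conditions: i-Bu2AlH (1.1 equiv), CH2Cl2, −78 °C; Rochelle salt
Reagents that add atoms: none
Why: Low-temperature half-reduction of a butenolide to the lactol (i-Bu2AlH lactone-to-lactol reduction), the ring holding the two carbon substituents of the trisubstituted alkene cis.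

Step 2
Reactants: 2 4-methyl-2,5-dihydrofuran-2-ol
Product: 3 (2Z)-2-methylpenta-2,4-dien-1-ol
Conditions: Ph3PCH3Br, KOt-Bu (2.2 equiv ylide), THF, 0 °C → rt
Reagents that add atoms: methylenetriphenylphosphorane, C=P(c1ccccc1)(c1ccccc1)c1ccccc1
Why: Wittig methylenation at the hemiacetal carbon of the lactol should give the diene with the Z geometry inherited from the ring.

Step 3
Reactants: 4 ethyl (2E)-3-methyl-4-oxobut-2-enoate
Product: 5 ethyl (2E)-4,4-dimethoxy-3-methylbut-2-enoate
Conditions: HC(OMe)3, MeOH, p-TsOH (cat.), rt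
Reagents that add atoms: trimethyl orthoformate, COC(OC)OC
Why: Acid-catalysed acetalisation masks the aldehyde so that the ester can be exchanged without isomerising the (E)-alkene.

Step 4
Reactants: 5 ethyl (2E)-4,4-dimethoxy-3-methylbut-2-enoate
Product: 6 (2E)-4,4-dimethoxy-3-methylbut-2-enoic acid
Conditions: LiOH, THF/H2O, 0 °C → rt; then cold 10% citric acid
Reagents that add atoms: lithium hydroxide, [Li+].[OH-]
Why: Saponification leaves the base-stable acetal and the alkene geometry untouched, and a brief cold weak-acid work-up frees the acid.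

Step 5
Reactants: 6 (2E)-4,4-dimethoxy-3-methylbut-2-enoic acid; 3 (2Z)-2-methylpenta-2,4-dien-1-ol
Product: 7 (2Z)-2-methylpenta-2,4-dien-1-yl (2E)-4,4-dimethoxy-3-methylbut-2-enoate
Conditions: EDC·HCl, DMAP (cat.), CH2Cl2, 0 °C → rt
Reagents that add atoms: none
Why: Carbodiimide (Steglich) esterification of a primary allylic alcohol proceeds under neutral conditions that preserve both alkene geometries.

Step 6
Reactants: 7 (2Z)-2-methylpenta-2,4-dien-1-yl (2E)-4,4-dimethoxy-3-methylbut-2-enoate
Product: 8 (2Z)-2-methylpenta-2,4-dien-1-yl (2E)-3-methyl-4-oxobut-2-enoate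
Conditions: 5% aq. oxalic acid on SiO2, CH2Cl2, rt
Reagents that add atoms: water, O
Why: The acetal of an α,β-unsaturated aldehyde hydrolyses under very mild acid, which should spare the dienyl ester.

Step 7
Reactants: 8 (2Z)-2-methylpenta-2,4-dien-1-yl (2E)-3-methyl-4-oxobut-2-enoate
Product: 9 (3aS,7S,7aS)-3a,7-dimethyl-1-oxo-1,3,3a,6,7,7a-hexahydro-2-benzofuran-7-carbaldehyde
Conditions: (R)-diphenylprolinol-derived B-(o-tolyl)oxazaborolidine protonated with Tf2NH (20 mol %), CH2Cl2 (0.02 M), −78 → −20 °C
Reagents that add atoms: none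
Why: Proposed new method: the boron Lewis acid binds the formyl oxygen of the s-trans enal, lowers the LUMO of the C5=C10 double bond and shields one of its faces, and the tethered (Z)-diene adds in a concerted asynchronous [4+2] in which the C4–C5 bond leads and the C1–C10 bond follows; the closest known reaction type is the oxazaborolidinium-catalysed enantioselective Diels–Alder reaction of α-substituted enals, including intramolecular cases of all-carbon-tethered trienals, and what is new is the ester tether and the (Z)-diene. Ring A closes as the cyclohexene of the [4+2] and the γ-lactone closes as the five-membered ring spanned by the three-atom C19–O–C6 tether across the new C4–C5 bond. The trans relation of H-5 and the C10 methyl follows from suprafacial addition to the (E)-alkene, the cis relation of C19 and C6 (hence 4β-CH2O and 5α-H) from the tether sitting on the inside position of the (Z)-diene, which allows only the cis-fused lactone with the tether carbonyl exo and the formyl group endo, and the absolute configuration from the catalyst. The step needs facial selectivity and freedom from alkene isomerisation or 1,5-hydrogen shift, and the low temperature of the catalysed reaction together with the fixed geometry of both alkenes should secure the latter.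

Step 8
Reactants: 9 (3aS,7S,7aS)-3a,7-dimethyl-1-oxo-1,3,3a,6,7,7a-hexahydro-2-benzofuran-7-carbaldehyde
Product: 10 (3aS,7S,7aS)-3a,7-dimethyl-1-oxooctahydro-2-benzofuran-7-carbaldehyde
Conditions: H2 (1 atm), Pd/C, EtOAc, rt
Reagents that add atoms: none
Why: Heterogeneous hydrogenation of the only C=C bond (C2=C3) should leave the non-enolisable aldehyde and the lactone untouched and creates no stereocentre.

Step 9
Reactants: 11 3-methylbut-2-en-1-ol (prenol)
Product: 12 tert-butyl[(3-methylbut-2-en-1-yl)oxy]diphenylsilane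
Conditions: TBDPSCl, imidazole, DMF, rt
Reagents that add atoms: tert-butyl(chloro)diphenylsilane, CC(C)(C)[Si](Cl)(c1ccccc1)c1ccccc1
Why: Standard silylation of a primary alcohol gives an ether that survives the later oxidation, ylide, hydride, radical and acid steps.

Step 10
Reactants: 12 tert-butyl[(3-methylbut-2-en-1-yl)oxy]diphenylsilane
Product: 13 (2E)-4-[(tert-butyldiphenylsilyl)oxy]-2-methylbut-2-en-1-ol
Conditions: SeO2 (0.1 equiv), t-BuOOH (3 equiv), CH2Cl2, 0 °C → rt
Reagents that add atoms: tert-butyl hydroperoxide, CC(C)(C)OO; selenium dioxide, O=[Se]=O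
Why: SeO2-catalysed allylic hydroxylation (ene reaction then [2,3] shift) of a prenyl ether takes place at the (E)-methyl group and so fixes the later 13E geometry.

Step 11
Reactants: 13 (2E)-4-[(tert-butyldiphenylsilyl)oxy]-2-methylbut-2-en-1-ol
Product: 14 {[(2E)-4-bromo-3-methylbut-2-en-1-yl]oxy}(tert-butyl)diphenylsilane
Conditions: CBr4, PPh3, CH2Cl2, 0 °C
Reagents that add atoms: carbon tetrabromide, BrC(Br)(Br)Br
Why: Appel bromination of the primary allylic alcohol occurs without allylic transposition or loss of alkene geometry.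

Step 12
Reactants: 14 {[(2E)-4-bromo-3-methylbut-2-en-1-yl]oxy}(tert-butyl)diphenylsilane
Product: 15 {(3E)-5-[(tert-butyldiphenylsilyl)oxy]-3-methylpent-3-en-1-yl}triphenylphosphonium bromide
Conditions: Ph3PCH3Br, n-BuLi, THF, −78 °C; then 14, −78 °C → rt
Reagents that add atoms: methylenetriphenylphosphorane, C=P(c1ccccc1)(c1ccccc1)c1ccccc1
Why: SN2 alkylation of methylenetriphenylphosphorane by a primary allylic bromide is the classical route to homoallylic phosphonium salts and adds C11.

Step 13
Reactants: 15 {(3E)-5-[(tert-butyldiphenylsilyl)oxy]-3-methylpent-3-en-1-yl}triphenylphosphonium bromide; 10 (3aS,7S,7aS)-3a,7-dimethyl-1-oxooctahydro-2-benzofuran-7-carbaldehyde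
Product: 17 lactone 10 carrying the (1Z,4E)-6-[(tert-butyldiphenylsilyl)oxy]-4-methylhexa-1,4-dien-1-yl chain in place of the formyl group, via phosphonium ylide 16 (not isolated)
Conditions: NaN(SiMe3)2, THF, −78 °C; then 10, −78 °C → rt
Reagents that add atoms: none
Why: Wittig olefination of the non-enolisable neopentyl aldehyde with a non-stabilised ylide should be faster than attack on the lactone and give mainly the (Z)-alkene, either isomer serving because C11 becomes a methylene later.

Step 14
Reactants: 17 dienyl lactone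
Product: 18 dienyl lactol (anomer mixture)
Conditions: i-Bu2AlH (1.2 equiv), CH2Cl2, −78 °C; Rochelle salt
Reagents that add atoms: none
Why: Low-temperature i-Bu2AlH reduction stops at the lactol and leaves the alkenes and the silyl ether alone.

Step 15
Reactants: 18 dienyl lactol
Product: 19 homopropargylic diol (free 19-OH; 6-OH epimer mixture)
Conditions: propargyl bromide, Zn dust, THF/sat. aq. NH4Cl, 0 °C → rt
Reagents that add atoms: propargyl bromide, C#CCBr
Why: Barbier propargylation of the lactol through the allenylzinc species (SE2') adds C7, C8 and C17 in one step and frees the C19 hydroxyl, the new carbinol centre at C6 being removed later.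

Step 16
Reactants: 19 homopropargylic diol
Product: 20 19-acetate of diol 19 (6-OH free)
Conditions: AcCl (1.1 equiv), 2,4,6-collidine, CH2Cl2, −78 → −40 °C
Reagents that add atoms: acetyl chloride, CC(Cl)=O
Why: Acetyl chloride with collidine acylates a primary alcohol in preference to a secondary one, here a secondary carbinol that is in addition flanked by C5 between two quaternary carbons.

Step 17
Reactants: 20 19-acetate with free 6-OH
Product: 21 O-(imidazol-1-ylthiocarbonyl) derivative of 20 at C6
Conditions: 1,1'-thiocarbonyldiimidazole, DMAP (cat.), ClCH2CH2Cl, 70 °C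
Reagents that add atoms: 1,1'-thiocarbonyldiimidazole, S=C(n1ccnc1)n1ccnc1
Why: Formation of the thiocarbonyl imidazolide of a hindered secondary alcohol is the standard activation for radical deoxygenation and tolerates the acetate and the alkyne.

Step 18
Reactants: 21 thiocarbonyl imidazolide
Product: 22 enyne with C6 as CH2 (5-(but-3-ynyl) chain; 19-OAc; 15-OTBDPS)
Conditions: Bu3SnH (1.3 equiv), AIBN (cat.), PhMe, 100 °C
Reagents that add atoms: none
Why: Barton–McCombie deoxygenation, in which the stannyl radical attacks the thiocarbonyl group far faster than it adds to the terminal alkyne and the C6 radical has no favourable cyclisation mode.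

Step 19
Reactants: 22 enyne
Product: 24 19-acetoxy-15-[(tert-butyldiphenylsilyl)oxy]labda-8(17),13E-diene, via vinylstannane 23 (not isolated)
Conditions: Bu3SnH (1.5 equiv, slow addition), AIBN, PhH (0.01 M), 80 °C; then CF3CO2H, CH2Cl2, −20 °C
Reagents that add atoms: none
Why: Stannyl radical addition to the terminal alkyne gives the C8 vinyl radical, which closes ring B by 6-exo-trig attack on C9 (Stork enyne radical cyclisation) through a chair transition state on the rigid ring A with C11 equatorial, so that the side chain ends β-equatorial with 9α-H, and ipso-protodestannylation then leaves the exocyclic methylene.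

Step 20
Reactants: 24 19-acetoxy-15-[(tert-butyldiphenylsilyl)oxy]labda-8(17),13E-diene
Product: 25 19-acetoxy-15-[(tert-butyldiphenylsilyl)oxy]labda-8(17),13E-dien-7α-ol
Conditions: SeO2 (0.5 equiv), t-BuOOH (2 equiv), CH2Cl2, 0 °C → rt
Reagents that add atoms: tert-butyl hydroperoxide, CC(C)(C)OO; selenium dioxide, O=[Se]=O
Why: SeO2 allylic hydroxylation of the exocyclic alkene (ene reaction at C17 with loss of the axial 7α-H, then [2,3] shift) returns the 8(17)-alkene and delivers oxygen axially to C7, while the 13-alkene is deactivated by its allylic silyloxy group as in geranyl-type ethers.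

Step 21
Reactants: 25 19-acetoxy-15-[(tert-butyldiphenylsilyl)oxy]labda-8(17),13E-dien-7α-ol
Product: 26 (13E)-7α,15-dihydroxylabda-8(17),13-dien-19-yl acetate (4S,5R,7R,9R,10S), the target
Conditions: HF·pyridine, pyridine, THF, 0 °C → rt
Reagents that add atoms: none
Why: Buffered fluoride cleaves the primary silyl ether and should leave the neopentyl acetate and both allylic alcohols intact.

**Compound list**

1 | 4-methylfuran-2(5H)-one | CC1=CC(=O)OC1 | starting material
2 | 4-methyl-2,5-dihydrofuran-2-ol | CC1=CC(O)OC1 | intermediate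
3 | (2Z)-2-methylpenta-2,4-dien-1-ol | OC/C(C)=C\C=C | intermediate
4 | ethyl (2E)-3-methyl-4-oxobut-2-enoate | CCOC(=O)/C=C(C)/C=O | starting material
5 | ethyl (2E)-4,4-dimethoxy-3-methylbut-2-enoate | CCOC(=O)/C=C(C)/C(OC)OC | intermediate
6 | (2E)-4,4-dimethoxy-3-methylbut-2-enoic acid | COC(OC)/C(C)=C/C(=O)O | intermediate
7 | (2Z)-2-methylpenta-2,4-dien-1-yl (2E)-4,4-dimethoxy-3-methylbut-2-enoate | COC(OC)/C(C)=C/C(=O)OC/C(C)=C\C=C | intermediate
8 | (2Z)-2-methylpenta-2,4-dien-1-yl (2E)-3-methyl-4-oxobut-2-enoate | O=C/C(C)=C/C(=O)OC/C(C)=C\C=C | intermediate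
9 | (3aS,7S,7aS)-3a,7-dimethyl-1-oxo-1,3,3a,6,7,7a-hexahydro-2-benzofuran-7-carbaldehyde (cis-fused lactone; 4β-CH2O, 5α-H, 10β-CH3 in labdane numbering) | O=C1[C@H]2[C@@](C)(CO1)C=CC[C@]2(C)C=O | intermediate
10 | (3aS,7S,7aS)-3a,7-dimethyl-1-oxooctahydro-2-benzofuran-7-carbaldehyde | O=C1[C@H]2[C@@](C)(CO1)CCC[C@]2(C)C=O | intermediate
11 | 3-methylbut-2-en-1-ol (prenol) | CC(C)=CCO | starting material
12 | tert-butyl[(3-methylbut-2-en-1-yl)oxy]diphenylsilane | CC(C)=CCO[Si](c1ccccc1)(c1ccccc1)C(C)(C)C | intermediate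
13 | (2E)-4-[(tert-butyldiphenylsilyl)oxy]-2-methylbut-2-en-1-ol | OC/C(C)=C/CO[Si](c1ccccc1)(c1ccccc1)C(C)(C)C | intermediate
14 | {[(2E)-4-bromo-3-methylbut-2-en-1-yl]oxy}(tert-butyl)diphenylsilane | BrC/C(C)=C/CO[Si](c1ccccc1)(c1ccccc1)C(C)(C)C | intermediate
15 | {(3E)-5-[(tert-butyldiphenylsilyl)oxy]-3-methylpent-3-en-1-yl}triphenylphosphonium bromide | [Br-].c1ccccc1[P+](c1ccccc1)(c1ccccc1)CC/C(C)=C/CO[Si](c1ccccc1)(c1ccccc1)C(C)(C)C | intermediate
16 | ylide of 15: {(3E)-5-[(tert-butyldiphenylsilyl)oxy]-3-methylpent-3-en-1-ylidene}triphenylphosphorane | c1ccccc1P(c1ccccc1)(c1ccccc1)=CC/C(C)=C/CO[Si](c1ccccc1)(c1ccccc1)C(C)(C)C | intermediate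
17 | lactone 10 with the (1Z,4E)-6-[(tert-butyldiphenylsilyl)oxy]-4-methylhexa-1,4-dien-1-yl chain in place of CHO; ring stereocentres unchanged | O=C1[C@H]2[C@@](C)(CO1)CCC[C@]2(C)/C=C\C/C(C)=C/CO[Si](c1ccccc1)(c1ccccc1)C(C)(C)C | intermediate
18 | lactol of 17 (anomer mixture) | OC1[C@H]2[C@@](C)(CO1)CCC[C@]2(C)/C=C\C/C(C)=C/CO[Si](c1ccccc1)(c1ccccc1)C(C)(C)C | intermediate
19 | homopropargylic diol: ring A with 4β-CH2OH, 5-CH(OH)CH2C≡CH (C6 epimers) and the 10-dienyl chain | C#CCC(O)[C@H]1[C@@](C)(CO)CCC[C@]1(C)/C=C\C/C(C)=C/CO[Si](c1ccccc1)(c1ccccc1)C(C)(C)C | intermediate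
20 | 19-acetate of diol 19 | C#CCC(O)[C@H]1[C@@](C)(COC(C)=O)CCC[C@]1(C)/C=C\C/C(C)=C/CO[Si](c1ccccc1)(c1ccccc1)C(C)(C)C | intermediate
21 | C6 O-(imidazol-1-ylthiocarbonyl) derivative of 20 | C#CCC(OC(=S)n1ccnc1)[C@H]1[C@@](C)(COC(C)=O)CCC[C@]1(C)/C=C\C/C(C)=C/CO[Si](c1ccccc1)(c1ccccc1)C(C)(C)C | intermediate
22 | enyne: ring A with 4β-CH2OAc, 5-(but-3-yn-1-yl) and the 10-dienyl chain | C#CCC[C@H]1[C@@](C)(COC(C)=O)CCC[C@]1(C)/C=C\C/C(C)=C/CO[Si](c1ccccc1)(c1ccccc1)C(C)(C)C | intermediate
23 | 17-(tributylstannyl) derivative of 24 (alkene isomer mixture) | CCCC[Sn](CCCC)(CCCC)C=C1CC[C@H]2[C@@](C)(COC(C)=O)CCC[C@]2(C)[C@H]1CC/C(C)=C/CO[Si](c1ccccc1)(c1ccccc1)C(C)(C)C | intermediate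
24 | 19-acetoxy-15-[(tert-butyldiphenylsilyl)oxy]labda-8(17),13E-diene | C=C1CC[C@H]2[C@@](C)(COC(C)=O)CCC[C@]2(C)[C@H]1CC/C(C)=C/CO[Si](c1ccccc1)(c1ccccc1)C(C)(C)C | intermediate
25 | 19-acetoxy-15-[(tert-butyldiphenylsilyl)oxy]labda-8(17),13E-dien-7α-ol | C=C1[C@H](O)C[C@H]2[C@@](C)(COC(C)=O)CCC[C@]2(C)[C@H]1CC/C(C)=C/CO[Si](c1ccccc1)(c1ccccc1)C(C)(C)C | intermediate
26 | (13E)-7α,15-dihydroxylabda-8(17),13-dien-19-yl acetate (4S,5R,7R,9R,10S) | C=C1[C@H](O)C[C@H]2[C@@](C)(COC(C)=O)CCC[C@]2(C)[C@H]1CC/C(C)=C/CO | target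

**Totals**

Total step count: 21. Longest linear sequence: 15 steps (steps 1, 2, 5–8, 13–21).

**Steps most likely to fail**

Step 7 (proposed new method). The catalysed cycloaddition may be too slow or poorly face-selective, because the catalyst-bound formyl group must sit endo beneath a hindered (Z)-diene and the ester tether must adopt its less favoured conformation; the acid may also isomerise or oligomerise the diene. Fallback, setting out from 8: thermal cycloaddition in toluene at 110 °C with BHT gives 9 together with the enantiomeric adduct F1. Condensation of the mixture with (1R,2R)-N,N'-dimethyl-1,2-diphenylethane-1,2-diamine gives the diastereomeric imidazolidine F2 (from 9) and imidazolidine F3 (from F1), which are separated by chromatography or crystallisation. Hydrolysis of F2 on wet silica gel returns to 9.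

Step 19. The vinyl radical may close 7-endo, the alkyne may simply be hydrostannylated, or the facial selectivity at C9 may be poor; C9 cannot be corrected afterwards. Fallback, setting out from 18, which places C9 next to a ketone so that it can be equilibrated:
- allyl (triphenylphosphoranylidene)acetate in toluene at 80 °C gives the hydroxy enoate F4;
- immediate acetylation (Ac2O, pyridine, DMAP) gives the acetate F5;
- conjugate reduction with [(Ph3P)CuH]6 in wet toluene gives the saturated allyl ester F6;
- Pd(PPh3)4 and morpholine give the acid F7;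
- (PhSe)2 and PBu3 give the Se-phenyl selenoester F8;
- Bu3SnH and AIBN in dilute benzene give the 8-ketone F9 by 6-exo acyl radical cyclisation, and DBU equilibrates C9 to the equatorial side chain;
- methylenation with Zn, CH2Br2 and TiCl4 returns to 24.

Step 20. Oxidation may occur at C12 of the side-chain alkene or at C9, or proceed further to the enone. Fallback, setting out from 24, which deactivates the side-chain alkene by a change of oxidation state: HF·pyridine gives the allylic alcohol F10; MnO2 gives the enal F11; SeO2 with t-BuOOH then gives the 7α-hydroxy enal F12; NaBH4 with CeCl3·7H2O in MeOH at 0 °C reduces the aldehyde and returns to 26.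

**Further compounds**

F1 | step 7 | (3aR,7R,7aR)-3a,7-dimethyl-1-oxo-1,3,3a,6,7,7a-hexahydro-2-benzofuran-7-carbaldehyde (enantiomer of 9) | O=C1[C@@H]2[C@](C)(CO1)C=CC[C@@]2(C)C=O
F2 | step 7 | (4R,5R)-1,3-dimethyl-4,5-diphenylimidazolidin-2-yl aminal of 9 | O=C1[C@H]2[C@@](C)(CO1)C=CC[C@]2(C)C1N(C)[C@H](c2ccccc2)[C@@H](c2ccccc2)N1C
F3 | step 7 | (4R,5R)-1,3-dimethyl-4,5-diphenylimidazolidin-2-yl aminal of F1 | O=C1[C@@H]2[C@](C)(CO1)C=CC[C@@]2(C)C1N(C)[C@H](c2ccccc2)[C@@H](c2ccccc2)N1C
F4 | step 19 | allyl (E)-enoate at C6=C7 with free 19-OH | C=CCOC(=O)/C=C/[C@H]1[C@@](C)(CO)CCC[C@]1(C)/C=C\C/C(C)=C/CO[Si](c1ccccc1)(c1ccccc1)C(C)(C)C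
F5 | step 19 | 19-acetate of F4 | C=CCOC(=O)/C=C/[C@H]1[C@@](C)(COC(C)=O)CCC[C@]1(C)/C=C\C/C(C)=C/CO[Si](c1ccccc1)(c1ccccc1)C(C)(C)C
F6 | step 19 | saturated allyl ester (C6, C7 as CH2) | C=CCOC(=O)CC[C@H]1[C@@](C)(COC(C)=O)CCC[C@]1(C)/C=C\C/C(C)=C/CO[Si](c1ccccc1)(c1ccccc1)C(C)(C)C
F7 | step 19 | C8 carboxylic acid | OC(=O)CC[C@H]1[C@@](C)(COC(C)=O)CCC[C@]1(C)/C=C\C/C(C)=C/CO[Si](c1ccccc1)(c1ccccc1)C(C)(C)C
F8 | step 19 | Se-phenyl selenoester of F7 | O=C(CC[C@H]1[C@@](C)(COC(C)=O)CCC[C@]1(C)/C=C\C/C(C)=C/CO[Si](c1ccccc1)(c1ccccc1)C(C)(C)C)[Se]c1ccccc1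
F9 | step 19 | 19-acetoxy-15-[(tert-butyldiphenylsilyl)oxy]-17-norlabd-13E-en-8-one | O=C1CC[C@H]2[C@@](C)(COC(C)=O)CCC[C@]2(C)[C@H]1CC/C(C)=C/CO[Si](c1ccccc1)(c1ccccc1)C(C)(C)C
F10 | step 20 | 19-acetoxylabda-8(17),13E-dien-15-ol | C=C1CC[C@H]2[C@@](C)(COC(C)=O)CCC[C@]2(C)[C@H]1CC/C(C)=C/CO
F11 | step 20 | 19-acetoxylabda-8(17),13E-dien-15-al | C=C1CC[C@H]2[C@@](C)(COC(C)=O)CCC[C@]2(C)[C@H]1CC/C(C)=C/C=O
F12 | step 20 | 19-acetoxy-7α-hydroxylabda-8(17),13E-dien-15-al | C=C1[C@H](O)C[C@H]2[C@@](C)(COC(C)=O)CCC[C@]2(C)[C@H]1CC/C(C)=C/C=O
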